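The flask starts with more J than Z, but the excess is 0.0280 M and step one spends one J per Z.

common to all: Z 0.093 M; J 0.121 M

| charge | time |
|---|---|
| Tuesday's | 40 s |
| Wednesday's | 100 s |

    Z + J → Z.J (k1 = 0.30 /M/s)
    Z.J ⇌ G (K2 = 1.3, k2 = 0.065 /s)
    J + G → J.G (k3 = 0.17 /M/s)

* which of these there is most of at the end, counted by the Z in it, Tuesday's (J.G / Z / G / Z.J)
* which of these there is most of at the end, counted by the Z in it, Wednesday's (J.G / Z / G / Z.J)
* amount of the one of these that there is most of at the end, in percent of the Z charged, Tuesday's
* amount of the one of these that there is most of at the end, in percent of the Z charged, Wednesday's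

For the next at the bench: Tuesday's and Wednesday's are the same charge, read at two times. The quantity to watch is the Z clock, the half-life of Z by step one at the c_J of the moment, ln of two over the step's constant times c_J; at the charge it reads 19.1 s. J is not to be topped up between readings: the clock goes inversely with c_J.

The clock lengthens as c_J falls. Without the J.G step, c_J minus c_Z stays constant, and the second-order integral leaves Z at 36.7% on Tuesday's and 15.0% on Wednesday's. The J.G step takes further J, so these are floors for Z.

G is fed from Z.J and stays below 1.3 times c_Z.J. That caps G at 35.8% on Tuesday's and 48.0% on Wednesday's. So Tuesday's should show Z ahead of G by at least 0.9 percentage points, and Z.J, which that cap does not bound, is the weak point of that call. Wednesday's should show G in front, below that cap.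

The forecast, close to this, says Z at 38% and then G at 33%, on the ground that “The first step slows sharply as J is used up”. On Tuesday's the flask gives Z at 37.6%. On Wednesday's it gives G at 33.7%.

On Tuesday's at 40 s, with 47% of J left, the Z clock reads 40.6 s, longer than the 11 s forward half-life of Z.J. In the neighbouring flask with 0.023 M of Z, 84.0% of J remains, step one is nearly pseudo-first-order, the clock moves from 19.1 s to 22.7 s, these two clocks put Z between 23.4% and 29.5%, and Z stands at 26.8%.

The rate constants belong to no real substance; what happens was integrated by code.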